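## Retrosynthetic overview
1. Target 29 comes from alkynol 28 by alkynol cycloisomerisation. The dihydrofuran is closed last because it is labile to acid and to oxidants.
2. 28 comes from bis-epoxide 25 by one base-triggered epoxide relay (Payne shift, then 5-exo opening). This closes the spiro-oxirane and the spiro-oxolane together and inverts C8 and C13 into place.
3. 25 comes from the tricyclic vinylogous ester 13 and (S)-iodide 18. The α′-alkylation makes C9–C11, a sulfur ylide brings C17, and the 6-ketone is reduced from the α face.
4. 13 comes from keto cyclopropane 11, where an enolate-triggered cyclopropane opening and alkylation closes ring A. 11 comes from diazo ester 9, where a rhodium carbene desymmetrisation closes the lactone and a cyclopropane at once.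
5. 9 comes from Birch reductive alkylation of methyl 3,5-dimethoxybenzoate. Ring order: B, then lactone (+ cyclopropane), then A, then oxirane + oxolane, then dihydrofuran.

Assumption: positions follow labdane numbering (C19 lactone C=O, C20 lactone CH2O, C17 oxirane CH2, C13 bis-spiro carbon). β is the face that carries C20. For steps 5 and 8 the sense of induction is unproven, so the catalyst antipode named may have to be exchanged for its mirror image; both antipodes are available.

## Route

Step 1
Reactants: 1 methyl 3,5-dimethoxybenzoate; 2 1-bromo-3-chloropropane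
Product: 3 methyl 1-(3-chloropropyl)-3,5-dimethoxycyclohexa-2,5-diene-1-carboxylate
Conditions: Li, NH3(l)/THF, t-BuOH (1 equiv), −78 °C; then 2
Reagents that add atoms: none
Why: Birch reduction–alkylation, in which the ester-stabilised dienolate is alkylated at the ipso carbon by the C–Br end only, giving quaternary C10 in a product that still has a mirror plane (no stereocentre yet).

Step 2
Reactants: 3 methyl 1-(3-chloropropyl)-3,5-dimethoxycyclohexa-2,5-diene-1-carboxylate
Product: 4 [1-(3-chloropropyl)-3,5-dimethoxycyclohexa-2,5-dien-1-yl]methanol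
Conditions: LiAlH4, Et2O, 0 °C
Reagents that add atoms: none
Why: Hydride reduction of the ester gives the C20 carbinol, while the primary chloride and both enol ethers survive at 0 °C under basic work-up.

Step 3
Reactants: 5 pyruvic acid; 6 4-methylbenzenesulfonohydrazide
Product: 7 2-(tosylhydrazono)propanoic acid
Conditions: MeOH, 23 °C
Reagents that add atoms: none
Why: Simple hydrazone condensation gives the crystalline carrier of C4, C18 and C19.

Step 4
Reactants: 4 [1-(3-chloropropyl)-3,5-dimethoxycyclohexa-2,5-dien-1-yl]methanol; 7 2-(tosylhydrazono)propanoic acid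
Product: 9 [1-(3-chloropropyl)-3,5-dimethoxycyclohexa-2,5-dien-1-yl]methyl 2-diazopropanoate, via hydrazone ester 8 (not isolated)
Conditions: DCC, DMAP (cat.), CH2Cl2, 0 °C; then DBU, 0 → 23 °C
Reagents that add atoms: none
Why: Steglich esterification followed by Bamford–Stevens-type loss of sulfinate from the α-keto ester tosylhydrazone gives the diazo ester under acid-free conditions that spare the enol ethers.

Step 5
Reactants: 9 [1-(3-chloropropyl)-3,5-dimethoxycyclohexa-2,5-dien-1-yl]methyl 2-diazopropanoate
Product: 11 8-oxo cyclopropane lactone, via enol ether cyclopropane 10 (not isolated)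
Conditions: Rh2(4S-MPPIM)4 (1 mol %), CH2Cl2, 40 °C, slow addition; then oxalic acid, THF–H2O, 0 °C
Reagents that add atoms: water, O
Why: Enantioselective intramolecular cyclopropanation with a chiral rhodium carboxamidate carbenoid, in which the tether lets the carbene reach only the face syn to C20 and the catalyst picks one of the two enantiotopic enol ether C=C bonds, so δ-lactone and cyclopropane close together and C10 (C20 β), C5 (H α), C4 and C6 are set at once; oxalic acid then hydrolyses only the remaining enol ether to the C8 ketone.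

Step 6
Reactants: 11 8-oxo cyclopropane lactone
Product: 13 tricyclic vinylogous ester, via potassium lactone enolate 12 (not isolated)
Conditions: KOt-Bu, THF, 0 → 40 °C
Reagents that add atoms: none
Why: Proposed new method: reversible enolisation at C7 makes the ketone a vinylogous donor that, together with 6-OMe, pushes open the strained C6–C4 bond to a conjugated 6-methoxy-enone and the lactone enolate (closest known type: base- or fluoride-induced opening of 2-oxy-cyclopropanecarboxylates to γ-oxo ester enolates), and this enolate is alkylated 6-exo-tet by the chloropropyl arm, a bridging that can occur in one sense only and so fixes C4 (methyl α, C19 β) and the trans A/B fusion.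

Step 7
Reactants: 14 3-bromobut-3-en-1-ol; 15 ethynyltrimethylsilane
Product: 16 3-methylidene-5-(trimethylsilyl)pent-4-yn-1-ol
Conditions: Pd(PPh3)2Cl2 (2 mol %), CuI (4 mol %), Et3N, THF, 23 °C
Reagents that add atoms: none
Why: Sonogashira coupling of the vinyl bromide gives the 2-substituted enyne (C11–C16) with no stereocentre.

Step 8
Reactants: 16 3-methylidene-5-(trimethylsilyl)pent-4-yn-1-ol
Product: 17 (S)-2-{2-[(trimethylsilyl)ethynyl]oxiran-2-yl}ethanol
Conditions: VO(OiPr)3 (1 mol %), C2-symmetric bishydroxamic acid ligand from (1R,2R)-cyclohexane-1,2-diamine (2 mol %), cumene hydroperoxide, toluene, 0 °C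
Reagents that add atoms: cumene hydroperoxide, CC(C)(OO)c1ccccc1
Why: Hydroxyl-directed vanadium-catalysed asymmetric epoxidation of a homoallylic alcohol, in which the chiral ligand selects the alkene face and sets C13 as S.

Step 9
Reactants: 17 (S)-2-{2-[(trimethylsilyl)ethynyl]oxiran-2-yl}ethanol
Product: 18 (S)-2-(2-iodoethyl)-2-[(trimethylsilyl)ethynyl]oxirane
Conditions: I2, PPh3, imidazole, CH2Cl2, 0 °C
Reagents that add atoms: iodine, II
Why: Appel-type (Garegg–Samuelsson) iodination of the primary alcohol under imidazole buffering leaves the oxirane and C13 untouched.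

Step 10
Reactants: 13 tricyclic vinylogous ester; 18 (S)-2-(2-iodoethyl)-2-[(trimethylsilyl)ethynyl]oxirane
Product: 19 C9-alkylated vinylogous ester
Conditions: LDA, THF–DMPU, −78 °C; then 18, −78 → −20 °C
Reagents that add atoms: none
Why: Stork–Danheiser kinetic α′-enolate alkylation makes C9–C11 with the primary iodide reacting faster than the oxirane, and the C9 configuration is irrelevant because C9 becomes sp2 in the next step.

Step 11
Reactants: 19 C9-alkylated vinylogous ester
Product: 22 6-oxo-8(9)-en-17-ol, via C8 spiro-oxirane 20 (not isolated), via dienol ether alcohol 21 (not isolated)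
Conditions: Me3SI, n-BuLi, THF, −10 °C, 45 min; 23 °C, 1 h; then oxalic acid, THF–H2O, 0 °C
Reagents that add atoms: trimethylsulfonium iodide, C[S+](C)C.[I-]; water, O
Why: Proposed new method: Corey–Chaykovsky 1,2-addition of dimethylsulfonium methylide to the vinylogous ester carbonyl (closest known type: the ylide step of the Garst–Spencer furan annulation on vinylogous thioesters) gives a 2-methoxyvinyl oxirane whose C8–O bond ionises under the push of the enol ether, the liberated C17 alkoxide removes H-9 to give the 8(9)-ene-17-ol, and mild acid then protonates the dienol ether kinetically at C7 to release the deconjugated 6-ketone; lactone and side-chain oxirane are spared because the ylide ignores esters and homologates oxiranes only with a large excess at room temperature.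

Step 12
Reactants: 22 6-oxo-8(9)-en-17-ol
Product: 23 6β,17-diol
Conditions: NaBH4, CeCl3·7H2O, MeOH, −78 → −40 °C; AcOH quench
Reagents that add atoms: none
Why: Luche reduction, in which the lactone bridge (C19/C20) blocks the β face so that hydride enters from the α face and sets the axial 6β-OH, while the cold, weakly acidic medium suppresses attack of O6 on C19.

Step 13
Reactants: 23 6β,17-diol
Product: 24 6β,17-diacetate
Conditions: Ac2O, DMAP, Et3N, CH2Cl2, 0 → 23 °C
Reagents that add atoms: acetic anhydride, CC(=O)OC(C)=O
Why: DMAP-catalysed acetylation installs the final 6β-acetate at once (blocking translactonisation) and masks O17 as a far more labile primary acetate.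

Step 14
Reactants: 24 6β,17-diacetate
Product: 25 8α,9α-epoxide
Conditions: mCPBA, NaHCO3, CH2Cl2, 0 °C
Reagents that add atoms: mCPBA, OOC(=O)c1cccc(Cl)c1
Why: Prilezhaev epoxidation of the only alkene, with the peracid approaching anti to axial C20 and 6β-OAc, so that the oxygen destined to become O9 is placed on the α face.

Step 15
Reactants: 25 8α,9α-epoxide
Product: 28 spiro-oxirane spiro-oxolane alkynol, via epoxy alcohol 26 (not isolated), via Payne isomer 27 (not isolated)
Conditions: K2CO3, MeOH, 0 → 23 °C
Reagents that add atoms: none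
Why: Proposed new method: methanolysis frees O17 and the alkyne C–H, Payne rearrangement lets O17 attack C8 from the β face (inversion gives oxirane O β and C17 α) and releases the 9α-alkoxide, which is drained irreversibly by 5-exo-tet opening of the side-chain oxirane at propargylic C13 (inversion, S to R), so two rings close in one pot (closest known types: Payne rearrangement with in situ trapping, and epoxide-opening cascades), while relief of the β-face crowding of C11 and C17 in 26 favours 27 and the hindered axial 6β-acetate survives.

Step 16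
Reactants: 28 spiro-oxirane spiro-oxolane alkynol
Product: 29 target CNP0173713.2
Conditions: Mo(CO)6 (25 mol %), Et3N, Et2O, hν (350 nm, pre-irradiation); then 28, 23 °C
Reagents that add atoms: none
Why: McDonald-type endo cycloisomerisation of a 1-alkyn-4-ol through a molybdenum vinylidene, in which O16 adds to C15 to give the 2,3-dihydrofuran in amine-buffered medium that preserves enol ether, oxirane, acetate and all stereocentres.

## Compound list
1 | methyl 3,5-dimethoxybenzoate | COC(=O)c1cc(OC)cc(OC)c1 | starting material
2 | 1-bromo-3-chloropropane | ClCCCBr | starting material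
3 | methyl 1-(3-chloropropyl)-3,5-dimethoxycyclohexa-2,5-diene-1-carboxylate (achiral) | COC(=O)C1(CCCCl)C=C(OC)CC(OC)=C1 | intermediate
4 | [1-(3-chloropropyl)-3,5-dimethoxycyclohexa-2,5-dien-1-yl]methanol (achiral) | OCC1(CCCCl)C=C(OC)CC(OC)=C1 | intermediate
5 | pyruvic acid | CC(=O)C(=O)O | starting material
6 | 4-methylbenzenesulfonohydrazide | Cc1ccc(cc1)S(=O)(=O)NN | starting material
7 | 2-(tosylhydrazono)propanoic acid | CC(=NNS(=O)(=O)c1ccc(C)cc1)C(=O)O | intermediate
8 | hydrazone ester of 4 with 7 (not isolated) | CC(=NNS(=O)(=O)c1ccc(C)cc1)C(=O)OCC1(CCCCl)C=C(OC)CC(OC)=C1 | intermediate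
9 | [1-(3-chloropropyl)-3,5-dimethoxycyclohexa-2,5-dien-1-yl]methyl 2-diazopropanoate | CC(=[N+]=[N-])C(=O)OCC1(CCCCl)C=C(OC)CC(OC)=C1 | intermediate
10 | enol ether cyclopropane (not isolated): 19,20-δ-lactone cis-fused to ring B, C4 bridging C5 and C6 on the β face (4-methyl exo), 6-OMe, 8-OMe enol ether, H-5 α, chloropropyl α and C20 β on C10 | CO[C@]12CC(OC)=C[C@]3(CCCCl)COC(=O)[C@@]1(C)[C@H]23 | intermediate
11 | 8-oxo cyclopropane lactone (as 10, with C8 ketone) | CO[C@]12CC(=O)C[C@]3(CCCCl)COC(=O)[C@@]1(C)[C@H]23 | intermediate
12 | potassium lactone enolate (not isolated): 6-methoxy-6-en-8-one, C4=C19 enolate, chloropropyl on C10 | COC1=CC(=O)C[C@]2(CCCCl)COC([O-])=C(C)[C@H]12.[K+] | intermediate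
13 | tricyclic vinylogous ester: trans-decalin, 19,20-olide on the β face, 4α-methyl, H-5 α, 6-methoxy-6-en-8-one | COC1=CC(=O)C[C@]23CCC[C@](C)(C(=O)OC2)[C@H]13 | intermediate
14 | 3-bromobut-3-en-1-ol | OCCC(Br)=C | starting material
15 | ethynyltrimethylsilane | C#C[Si](C)(C)C | starting material
16 | 3-methylidene-5-(trimethylsilyl)pent-4-yn-1-ol | C=C(CCO)C#C[Si](C)(C)C | intermediate
17 | (S)-2-{2-[(trimethylsilyl)ethynyl]oxiran-2-yl}ethanol | OCC[C@]1(C#C[Si](C)(C)C)CO1 | intermediate
18 | (S)-2-(2-iodoethyl)-2-[(trimethylsilyl)ethynyl]oxirane | ICC[C@]1(C#C[Si](C)(C)C)CO1 | intermediate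
19 | C9-alkylated vinylogous ester (13 carrying the C11–C16 chain at C9; C9 epimers converge; 13S) | COC1=CC(=O)C(CC[C@]4(C#C[Si](C)(C)C)CO4)[C@]23CCC[C@](C)(C(=O)OC2)[C@H]13 | intermediate
20 | C8 spiro-oxirane of 19 (not isolated; C8 and C9 configurations are erased in the next event) | COC1=CC5(CO5)C(CC[C@]4(C#C[Si](C)(C)C)CO4)[C@]23CCC[C@](C)(C(=O)OC2)[C@H]13 | intermediate
21 | dienol ether alcohol (not isolated): 6-methoxy-6,8(9)-diene-17-ol | COC1=CC(CO)=C(CC[C@]4(C#C[Si](C)(C)C)CO4)[C@]23CCC[C@](C)(C(=O)OC2)[C@H]13 | intermediate
22 | 6-oxo-8(9)-en-17-ol | O=C1CC(CO)=C(CC[C@]4(C#C[Si](C)(C)C)CO4)[C@]23CCC[C@](C)(C(=O)OC2)[C@H]13 | intermediate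
23 | 6β,17-diol | O[C@@H]1CC(CO)=C(CC[C@]4(C#C[Si](C)(C)C)CO4)[C@]23CCC[C@](C)(C(=O)OC2)[C@H]13 | intermediate
24 | 6β,17-diacetate | CC(=O)O[C@@H]1CC(COC(C)=O)=C(CC[C@]4(C#C[Si](C)(C)C)CO4)[C@]23CCC[C@](C)(C(=O)OC2)[C@H]13 | intermediate
25 | 8α,9α-epoxide of 24 (C11 and C17 β) | CC(=O)O[C@@H]1C[C@@]5(COC(C)=O)O[C@@]5(CC[C@]4(C#C[Si](C)(C)C)CO4)[C@]23CCC[C@](C)(C(=O)OC2)[C@H]13 | intermediate
26 | epoxy alcohol (not isolated): 8α,9α-epoxy-17-ol, terminal alkyne, 6β-OAc | CC(=O)O[C@@H]1C[C@@]5(CO)O[C@@]5(CC[C@]4(C#C)CO4)[C@]23CCC[C@](C)(C(=O)OC2)[C@H]13 | intermediate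
27 | Payne isomer (not isolated): 8β,17-epoxide (O β, C17 α), 9α-OH | CC(=O)O[C@@H]1C[C@@]5(CO5)[C@](O)(CC[C@]4(C#C)CO4)[C@]23CCC[C@](C)(C(=O)OC2)[C@H]13 | intermediate
28 | spiro-oxirane spiro-oxolane alkynol: 9α,13-epoxide, 13R, C13 bearing ethynyl and CH2OH | CC(=O)O[C@@H]1C[C@@]2(CO2)[C@]2(CC[C@](CO)(C#C)O2)[C@]23CCC[C@](C)(C(=O)OC2)[C@H]13 | intermediate
29 | CNP0173713.2 (4S,5R,6R,8R,9S,10S,13R) | CC(=O)O[C@@H]1C[C@@]2(CO2)[C@]2(CC[C@]3(C=COC3)O2)[C@]23CCC[C@](C)(C(=O)OC2)[C@H]13 | target

## Count and risk
Total steps: 16. Longest linear sequence: 12 (steps 1, 2, 4, 5, 6, 10, 11, 12, 13, 14, 15, 16).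

**Step 5.** The methyl-bearing carbenoid may undergo a 1,2-hydride shift to the acrylate, and selection between the enantiotopic alkenes is untested.
- The fallback sets out from 4 and comes back at 10. It removes the β-hydrogens from the carbene and adds the methyl group afterwards.
- 4 is acylated with 2,5-dioxopyrrolidin-1-yl 2-diazoacetate to give the dienylmethyl diazoacetate F1.
- Rh2(5S-MEPY)4 then performs the best-precedented case, a homoallylic diazoacetate, to give the nor-methyl cyclopropane lactone F2.
- The cyclopropyl lactone enolate of F2 (LDA, −78 °C) is methylated with MeI on its only open, exo face to give 10.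

**Step 11.** The ylide may be too slow on the deactivated carbonyl, may touch the side-chain oxirane, or the cation may collapse to the conjugated enone.
- The fallback sets out from 19 and comes back at 21. It makes C8–C17 by cross-coupling rather than carbonyl addition.
- KHMDS and N-(5-chloropyridin-2-yl)bis(trifluoromethanesulfonimide) convert 19 to the dienyl triflate F3.
- Stille hydroxymethylation with (tributylstannyl)methanol (Pd2(dba)3, AsPh3, LiCl, NMP, 23–40 °C) gives 21. At this temperature zerovalent palladium should insert into the triflate faster than it ionises the silyl-capped alkynyl oxirane.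
- 21 is hydrolysed as before.

**Step 15.** The Payne equilibrium, 6-endo opening, or loss or migration of the 6-acetate may spoil the relay.
- The fallback sets out from 25 and comes back at 28. It separates the two ring closures and switches the second from nucleophile activation to electrophile activation.
- Methanolysis is stopped at −20 °C and the equilibrated pair 26/27 is isolated. Both are already listed, so entry F0 holds no compound.
- Camphorsulfonic acid (5 mol %) in CH2Cl2 at −20 °C then opens the protonated side-chain oxirane of 27 at its tertiary propargylic carbon (5-exo, inversion).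
- Recovered 26 is re-equilibrated with base.

Further compounds
F1 | step 5 | [1-(3-chloropropyl)-3,5-dimethoxycyclohexa-2,5-dien-1-yl]methyl 2-diazoacetate | [N-]=[N+]=CC(=O)OCC1(CCCCl)C=C(OC)CC(OC)=C1
F2 | step 5 | nor-methyl cyclopropane lactone (10 with H in place of the 4-methyl group) | CO[C@]12CC(OC)=C[C@]3(CCCCl)COC(=O)[C@H]1[C@H]23
F3 | step 11 | dienyl triflate (6-methoxy-6,8(9)-dien-8-yl trifluoromethanesulfonate of 19) | COC1=CC(OS(=O)(=O)C(F)(F)F)=C(CC[C@]4(C#C[Si](C)(C)C)CO4)[C@]23CCC[C@](C)(C(=O)OC2)[C@H]13
F0 | step 15 | none | none
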